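## Plan

- **Cuts:** first the four O-benzyl masks of the phenols, then C8–OMe (back through C8–Br to C8–H). Ring C is then cut at O1–C8a and C4–C4a, and the resulting keto ester at C2–C3.
- **Enabling feature:** O1 and C4 are bonded to the adjacent ring A carbons C8a and C4a. The oxygen on C5, next to C4a, polarises a C4a≡C8a aryne so that a nucleophile enters at C8a and the carbanion arises at C4a, where the acyl carbon C4 must bond.
- **Forward, rings A and B:** both are taken ready-made from methyl 3,5-bis(benzyloxy)-4-methoxybenzoate. One portion is degraded (CO2Me to OH) and made into the o-silylaryl triflate; the other is extended by Claisen condensation to the α-methoxy-β-keto ester.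
- **Forward, ring C:** it is the only ring built, and it closes when the aryne takes up the enolate oxygen and the ester carbonyl. Bromination and methoxylation at C8 and hydrogenolysis follow.
- **Stereochemistry:** the target has no stereocentre. The one stereocentre met on the way (Cα of the racemic keto ester) disappears on enolisation.

Key step: step 8

Assumption: methyl 3,5-dihydroxy-4-methoxybenzoate (methyl 4-O-methylgallate) is bought as such, being the catalogue methyl ester of the equally available acid.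

## Route

Step 1
Reactants: 1 methyl 3,5-dihydroxy-4-methoxybenzoate
Product: 2 methyl 3,5-bis(benzyloxy)-4-methoxybenzoate
Conditions: BnBr (2.4 equiv), K2CO3, DMF, 60 °C
Reagents that add atoms: benzyl bromide, BrCc1ccccc1
Why: Williamson ether synthesis, in which K2CO3 deprotonates only the two phenols and the reactive benzylic bromide alkylates them while the methyl ester and the methyl ether stay untouched.

Step 2
Reactants: 2 methyl 3,5-bis(benzyloxy)-4-methoxybenzoate
Product: 3 [3,5-bis(benzyloxy)-4-methoxyphenyl]methanol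
Conditions: LiAlH4, THF, 0 °C → rt
Reagents that add atoms: none
Why: Hydride reduction of an aromatic ester to the benzylic alcohol, to which aryl benzyl and aryl methyl ethers are inert.

Step 3
Reactants: 3 [3,5-bis(benzyloxy)-4-methoxyphenyl]methanol
Product: 4 3,5-bis(benzyloxy)-4-methoxybenzaldehyde
Conditions: activated MnO2, CH2Cl2, rt
Reagents that add atoms: none
Why: Benzylic alcohol oxidation on MnO2, which stops at the aldehyde and leaves the ethers alone.

Step 4
Reactants: 4 3,5-bis(benzyloxy)-4-methoxybenzaldehyde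
Product: 6 3,5-bis(benzyloxy)-4-methoxyphenol, via aryl formate 5 (not isolated)
Conditions: mCPBA, CH2Cl2, 0 °C → rt; aq. NaHCO3 wash; crude material, K2CO3 (cat.), MeOH, rt
Reagents that add atoms: mCPBA (3-chloroperoxybenzoic acid), O=C(OO)c1cccc(Cl)c1
Why: Baeyer–Villiger oxidation of an electron-rich benzaldehyde (the peracid counterpart of the Dakin reaction), in which the trialkoxyphenyl group migrates from the Criegee adduct to give formate 5, cleaved at once by base-catalysed methanolysis.

Step 5
Reactants: 6 3,5-bis(benzyloxy)-4-methoxyphenol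
Product: 7 3,5-bis(benzyloxy)-2-bromo-4-methoxyphenol
Conditions: NBS (1.0 equiv), CH2Cl2, −78 → 0 °C, dark
Reagents that add atoms: N-bromosuccinimide, O=C1CCC(=O)N1Br
Why: Electrophilic aromatic bromination directed by the free phenol, where the para position carries the methoxy group and the two ortho positions are equivalent by symmetry, so one equivalent of NBS at low temperature can give only this monobromide.

Step 6
Reactants: 7 3,5-bis(benzyloxy)-2-bromo-4-methoxyphenol
Product: 10 3,5-bis(benzyloxy)-4-methoxy-2-(trimethylsilyl)phenyl trifluoromethanesulfonate, via silyl ether 8 (not isolated), via lithium phenoxide 9 (not isolated)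
Conditions: HMDS, THF, 70 °C, then evaporation; n-BuLi (1.1 equiv), THF, −78 °C; Tf2O (1.2 equiv), −78 → 0 °C
Reagents that add atoms: hexamethyldisilazane, C[Si](C)(C)N[Si](C)(C)C; trifluoromethanesulfonic anhydride, O=S(=O)(OS(=O)(=O)C(F)(F)F)C(F)(F)F
Why: The standard one-flask sequence to o-silylaryl triflates (O-silylation, bromine–lithium exchange, retro-Brook 1,3-shift of silicon from oxygen to carbon, O-triflation of the phenoxide), in which exchange and silyl shift at −78 °C should be far faster than deprotonation of the benzyl ethers.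

Step 7
Reactants: 2 methyl 3,5-bis(benzyloxy)-4-methoxybenzoate; 11 methyl methoxyacetate
Product: 12 methyl 3-[3,5-bis(benzyloxy)-4-methoxyphenyl]-2-methoxy-3-oxopropanoate (racemic)
Conditions: 11 (2.5 equiv), LDA (2.6 equiv), THF, −78 °C; then 2, −78 → 0 °C; 1 M HCl quench
Reagents that add atoms: none
Why: Crossed Claisen condensation between a preformed ester enolate and a benzoate that cannot enolise, driven by deprotonation of the β-keto ester by the excess enolate; the new stereocentre forms racemic and is erased in step 8.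

Step 8
Reactants: 10 3,5-bis(benzyloxy)-4-methoxy-2-(trimethylsilyl)phenyl trifluoromethanesulfonate; 12 methyl 3-[3,5-bis(benzyloxy)-4-methoxyphenyl]-2-methoxy-3-oxopropanoate
Product: 16 5,7-bis(benzyloxy)-2-[3,5-bis(benzyloxy)-4-methoxyphenyl]-3,6-dimethoxy-4H-chromen-4-one, via aryne 13 (not isolated), via cesium enolate 14 (not isolated), via aryl anion 15 (not isolated)
Conditions: 12 (1.3 equiv), CsF (4 equiv), THF, 65 °C; 10 added slowly by syringe pump
Reagents that add atoms: none
Why: Proposed new method: CsF strips the silyl group from 10 with loss of triflate to release aryne 13 and also deprotonates 12, so that the oxygen of enolate 14 adds to C8a, the aryl anion 15 formed at C4a attacks the ester carbonyl held cis to it across the new enol ether, and methoxide leaves; O1–C8a and C4–C4a form and ring C closes by a 6-exo-trig acyl substitution. The closest known reaction type is the annulation of arynes with salicylate esters to xanthones (phenoxide addition, then acyl capture of the aryl anion), and 14 is the open-chain counterpart of a salicylate, but this course has not been shown for an acyclic β-keto ester enolate. The side of addition is fixed by the C5 benzyloxy group, whose inductive pull distorts the aryne so that C8a is the more electrophilic carbon and the charge builds up at C4a beside that oxygen, as is general for 3-alkoxyarynes. The selectivity that remains unproven is O- against C-arylation, since simple β-keto esters are known to C-arylate and then insert the aryne into their Cα–C(=O) bond; here the fully substituted, methoxy-bearing Cα, the loosely paired cesium cation and an asynchronous addition in which the ester carbonyl already stabilises the developing C4a carbanion through a six-membered array are relied on to favour oxygen. THF replaces the more acidic acetonitrile, 10 meets an excess of 14, and the released methoxide regenerates 14 from 12, so that 15 should cyclise before it is protonated. No stereocentre is formed, and the enolate geometry needed (O− cis to CO2Me) is the cesium-chelated one, which also places ring B next to the smaller methoxy group.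

Step 9
Reactants: 16 5,7-bis(benzyloxy)-2-[3,5-bis(benzyloxy)-4-methoxyphenyl]-3,6-dimethoxy-4H-chromen-4-one
Product: 17 5,7-bis(benzyloxy)-2-[3,5-bis(benzyloxy)-4-methoxyphenyl]-8-bromo-3,6-dimethoxy-4H-chromen-4-one
Conditions: NBS (1.05 equiv), DMF, 0 °C → rt, dark
Reagents that add atoms: N-bromosuccinimide, O=C1CCC(=O)N1Br
Why: Electrophilic aromatic bromination at the only C–H of ring A, which is ortho to O1 and to the C7 oxygen and para to the C5 oxygen and should therefore react well before C2′/C6′ of ring B, which have only two activating oxygens and are tied to the electron-poor C2.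

Step 10
Reactants: 17 5,7-bis(benzyloxy)-2-[3,5-bis(benzyloxy)-4-methoxyphenyl]-8-bromo-3,6-dimethoxy-4H-chromen-4-one
Product: 18 5,7-bis(benzyloxy)-2-[3,5-bis(benzyloxy)-4-methoxyphenyl]-3,6,8-trimethoxy-4H-chromen-4-one
Conditions: NaOMe (25% in MeOH, excess), CuBr (0.3 equiv), DMF, 110 °C
Reagents that add atoms: sodium methoxide, [Na+].[O-]C
Why: Copper-catalysed Ullmann-type exchange of an aryl bromide for methoxide, the established way from 8-bromoflavones to 8-methoxyflavones, under which benzyl ethers and the pyranone should persist.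

Step 11
Reactants: 18 5,7-bis(benzyloxy)-2-[3,5-bis(benzyloxy)-4-methoxyphenyl]-3,6,8-trimethoxy-4H-chromen-4-one
Product: 19 5,7-dihydroxy-2-(3,5-dihydroxy-4-methoxyphenyl)-3,6,8-trimethoxy-4H-chromen-4-one (5,7,3′,5′-tetrahydroxy-3,6,8,4′-tetramethoxyflavone)
Conditions: H2 (1 atm), Pd/C (10%), THF–MeOH, rt
Reagents that add atoms: none
Why: Catalytic hydrogenolysis of the four aryl benzyl ethers under one atmosphere of hydrogen, conditions under which the tetrasubstituted C2=C3 bond, the carbonyl group and the methyl ethers of a flavone are not reduced.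

## Compound list

1 | methyl 3,5-dihydroxy-4-methoxybenzoate | COC(=O)c1cc(O)c(OC)c(O)c1 | starting material
2 | methyl 3,5-bis(benzyloxy)-4-methoxybenzoate | COC(=O)c1cc(OCc2ccccc2)c(OC)c(OCc2ccccc2)c1 | intermediate
3 | [3,5-bis(benzyloxy)-4-methoxyphenyl]methanol | OCc1cc(OCc2ccccc2)c(OC)c(OCc2ccccc2)c1 | intermediate
4 | 3,5-bis(benzyloxy)-4-methoxybenzaldehyde | O=Cc1cc(OCc2ccccc2)c(OC)c(OCc2ccccc2)c1 | intermediate
5 | 3,5-bis(benzyloxy)-4-methoxyphenyl formate | O=COc1cc(OCc2ccccc2)c(OC)c(OCc2ccccc2)c1 | intermediate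
6 | 3,5-bis(benzyloxy)-4-methoxyphenol | Oc1cc(OCc2ccccc2)c(OC)c(OCc2ccccc2)c1 | intermediate
7 | 3,5-bis(benzyloxy)-2-bromo-4-methoxyphenol | Oc1cc(OCc2ccccc2)c(OC)c(OCc2ccccc2)c1Br | intermediate
8 | [3,5-bis(benzyloxy)-2-bromo-4-methoxyphenoxy]trimethylsilane | C[Si](C)(C)Oc1cc(OCc2ccccc2)c(OC)c(OCc2ccccc2)c1Br | intermediate
9 | lithium 3,5-bis(benzyloxy)-4-methoxy-2-(trimethylsilyl)phenoxide | [Li+].[O-]c1cc(OCc2ccccc2)c(OC)c(OCc2ccccc2)c1[Si](C)(C)C | intermediate
10 | 3,5-bis(benzyloxy)-4-methoxy-2-(trimethylsilyl)phenyl trifluoromethanesulfonate | C[Si](C)(C)c1c(OS(=O)(=O)C(F)(F)F)cc(OCc2ccccc2)c(OC)c1OCc1ccccc1 | intermediate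
11 | methyl methoxyacetate | COCC(=O)OC | starting material
12 | methyl 3-[3,5-bis(benzyloxy)-4-methoxyphenyl]-2-methoxy-3-oxopropanoate (racemic) | COC(=O)C(OC)C(=O)c1cc(OCc2ccccc2)c(OC)c(OCc2ccccc2)c1 | intermediate
13 | 3,5-bis(benzyloxy)-4-methoxybenzyne (triple bond C1–C2) | C1#CC(OCc2ccccc2)=C(OC)C(OCc2ccccc2)=C1 | intermediate
14 | cesium (1E)-1-[3,5-bis(benzyloxy)-4-methoxyphenyl]-2,3-dimethoxy-3-oxoprop-1-en-1-olate (O− cis to CO2Me) | [Cs+].[O-]/C(c1cc(OCc2ccccc2)c(OC)c(OCc2ccccc2)c1)=C(\C(=O)OC)OC | intermediate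
15 | methyl (2E)-3-[3,5-bis(benzyloxy)-2-cesio-4-methoxyphenoxy]-3-[3,5-bis(benzyloxy)-4-methoxyphenyl]-2-methoxyprop-2-enoate (aryl anion at C4a, aryloxy cis to CO2Me) | [Cs+].COC(=O)/C(OC)=C(\Oc1cc(OCc2ccccc2)c(OC)c(OCc2ccccc2)[c-]1)c1cc(OCc2ccccc2)c(OC)c(OCc2ccccc2)c1 | intermediate
16 | 5,7-bis(benzyloxy)-2-[3,5-bis(benzyloxy)-4-methoxyphenyl]-3,6-dimethoxy-4H-chromen-4-one | COc1c(OCc2ccccc2)cc2oc(-c3cc(OCc4ccccc4)c(OC)c(OCc4ccccc4)c3)c(OC)c(=O)c2c1OCc1ccccc1 | intermediate
17 | 5,7-bis(benzyloxy)-2-[3,5-bis(benzyloxy)-4-methoxyphenyl]-8-bromo-3,6-dimethoxy-4H-chromen-4-one | COc1c(OCc2ccccc2)c(Br)c2oc(-c3cc(OCc4ccccc4)c(OC)c(OCc4ccccc4)c3)c(OC)c(=O)c2c1OCc1ccccc1 | intermediate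
18 | 5,7-bis(benzyloxy)-2-[3,5-bis(benzyloxy)-4-methoxyphenyl]-3,6,8-trimethoxy-4H-chromen-4-one | COc1c(OCc2ccccc2)c(OC)c2oc(-c3cc(OCc4ccccc4)c(OC)c(OCc4ccccc4)c3)c(OC)c(=O)c2c1OCc1ccccc1 | intermediate
19 | 5,7-dihydroxy-2-(3,5-dihydroxy-4-methoxyphenyl)-3,6,8-trimethoxy-4H-chromen-4-one | COc1c(O)cc(-c2oc3c(OC)c(O)c(OC)c(O)c3c(=O)c2OC)cc1O | target

## Step count and risks

Total step count: 11. Longest linear sequence: 10 steps (steps 1 to 6 and 8 to 11, from 1 to 19). Step 7 is a one-step branch from 2.

**First, step 8.**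
- **What may go wrong:** the ambident enolate is arylated at carbon, after which the aryl anion adds to the ketone and the aryne ends up inserted into the Cα–C(=O) bond. Alternatively, the aryl anion is protonated before it reaches the ester.
- **Fallback:** ring C is built by the Baker–Venkataraman route, which closes O1–C2 instead. It sets out from 7 and 2 and comes back at 16.
- Bromophenol 7 is treated with two equivalents of n-BuLi (THF, −78 °C) and the lithiated phenoxide is acylated with commercial N,2-dimethoxy-N-methylacetamide. This should give 1-[2,4-bis(benzyloxy)-6-hydroxy-3-methoxyphenyl]-2-methoxyethan-1-one F1.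
- Ester 2 is saponified (LiOH, THF–water) to 3,5-bis(benzyloxy)-4-methoxybenzoic acid F2. Oxalyl chloride with catalytic DMF turns it into 3,5-bis(benzyloxy)-4-methoxybenzoyl chloride F3.
- O-Aroylation of F1 with F3 (pyridine, DMAP) should give 3,5-bis(benzyloxy)-4-methoxy-2-(methoxyacetyl)phenyl 3,5-bis(benzyloxy)-4-methoxybenzoate F4.
- KOt-Bu in THF brings about the acyl shift to 1-[2,4-bis(benzyloxy)-6-hydroxy-3-methoxyphenyl]-3-[3,5-bis(benzyloxy)-4-methoxyphenyl]-2-methoxypropane-1,3-dione F5.
- Catalytic p-TsOH in warm toluene then cyclodehydrates F5 to 16.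

**Second, step 10.**
- **What may go wrong:** reductive loss of bromine, and opening of the pyranone by methoxide at the temperature that a bromide flanked on both sides demands.
- **Fallback:** the C8 oxygen is brought in through boron and methylated afterwards. It sets out from 17 and comes back at 18.
- Miyaura borylation (B2pin2, Pd(OAc)2, SPhos, KOAc, dioxane, 100 °C) should give 5,7-bis(benzyloxy)-2-[3,5-bis(benzyloxy)-4-methoxyphenyl]-3,6-dimethoxy-8-(4,4,5,5-tetramethyl-1,3,2-dioxaborolan-2-yl)-4H-chromen-4-one F6.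
- Oxidation with sodium perborate (NaBO3) in THF–water should give 5,7-bis(benzyloxy)-2-[3,5-bis(benzyloxy)-4-methoxyphenyl]-8-hydroxy-3,6-dimethoxy-4H-chromen-4-one F7.
- Methylation (MeI, K2CO3, acetone) leads to 18.

**Third, step 9.**
- **What may go wrong:** competing bromination of ring B at C2′/C6′, or over-bromination.
- **Fallback:** a free 5-hydroxy group, para to C8, is used as the activator. It sets out from 16 and comes back at 19.
- Chelation-controlled removal of the 5-O-benzyl group next to the C4 carbonyl (BCl3, 1 equiv, CH2Cl2, −78 °C) should give 7-(benzyloxy)-2-[3,5-bis(benzyloxy)-4-methoxyphenyl]-5-hydroxy-3,6-dimethoxy-4H-chromen-4-one F8.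
- NBS then attacks the strongly activated C8 to give 7-(benzyloxy)-2-[3,5-bis(benzyloxy)-4-methoxyphenyl]-8-bromo-5-hydroxy-3,6-dimethoxy-4H-chromen-4-one F9.
- CuBr/NaOMe in DMF, which is known to tolerate free hydroxy groups on bromoflavones, should give 7-(benzyloxy)-2-[3,5-bis(benzyloxy)-4-methoxyphenyl]-5-hydroxy-3,6,8-trimethoxy-4H-chromen-4-one F10.
- Hydrogenolysis (H2, Pd/C) of the three remaining benzyl ethers gives 19.

## Further compounds

F1 | step 8 | 1-[2,4-bis(benzyloxy)-6-hydroxy-3-methoxyphenyl]-2-methoxyethan-1-one | COCC(=O)c1c(O)cc(OCc2ccccc2)c(OC)c1OCc1ccccc1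
F2 | step 8 | 3,5-bis(benzyloxy)-4-methoxybenzoic acid | OC(=O)c1cc(OCc2ccccc2)c(OC)c(OCc2ccccc2)c1
F3 | step 8 | 3,5-bis(benzyloxy)-4-methoxybenzoyl chloride | ClC(=O)c1cc(OCc2ccccc2)c(OC)c(OCc2ccccc2)c1
F4 | step 8 | 3,5-bis(benzyloxy)-4-methoxy-2-(methoxyacetyl)phenyl 3,5-bis(benzyloxy)-4-methoxybenzoate | COCC(=O)c1c(OC(=O)c2cc(OCc3ccccc3)c(OC)c(OCc3ccccc3)c2)cc(OCc2ccccc2)c(OC)c1OCc1ccccc1
F5 | step 8 | 1-[2,4-bis(benzyloxy)-6-hydroxy-3-methoxyphenyl]-3-[3,5-bis(benzyloxy)-4-methoxyphenyl]-2-methoxypropane-1,3-dione | COC(C(=O)c1cc(OCc2ccccc2)c(OC)c(OCc2ccccc2)c1)C(=O)c1c(O)cc(OCc2ccccc2)c(OC)c1OCc1ccccc1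
F6 | step 10 | 5,7-bis(benzyloxy)-2-[3,5-bis(benzyloxy)-4-methoxyphenyl]-3,6-dimethoxy-8-(4,4,5,5-tetramethyl-1,3,2-dioxaborolan-2-yl)-4H-chromen-4-one | COc1c(OCc2ccccc2)c(B2OC(C)(C)C(C)(C)O2)c2oc(-c3cc(OCc4ccccc4)c(OC)c(OCc4ccccc4)c3)c(OC)c(=O)c2c1OCc1ccccc1
F7 | step 10 | 5,7-bis(benzyloxy)-2-[3,5-bis(benzyloxy)-4-methoxyphenyl]-8-hydroxy-3,6-dimethoxy-4H-chromen-4-one | COc1c(OCc2ccccc2)c(O)c2oc(-c3cc(OCc4ccccc4)c(OC)c(OCc4ccccc4)c3)c(OC)c(=O)c2c1OCc1ccccc1
F8 | step 9 | 7-(benzyloxy)-2-[3,5-bis(benzyloxy)-4-methoxyphenyl]-5-hydroxy-3,6-dimethoxy-4H-chromen-4-one | COc1c(OCc2ccccc2)cc2oc(-c3cc(OCc4ccccc4)c(OC)c(OCc4ccccc4)c3)c(OC)c(=O)c2c1O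
F9 | step 9 | 7-(benzyloxy)-2-[3,5-bis(benzyloxy)-4-methoxyphenyl]-8-bromo-5-hydroxy-3,6-dimethoxy-4H-chromen-4-one | COc1c(OCc2ccccc2)c(Br)c2oc(-c3cc(OCc4ccccc4)c(OC)c(OCc4ccccc4)c3)c(OC)c(=O)c2c1O
F10 | step 9 | 7-(benzyloxy)-2-[3,5-bis(benzyloxy)-4-methoxyphenyl]-5-hydroxy-3,6,8-trimethoxy-4H-chromen-4-one | COc1c(OCc2ccccc2)c(OC)c2oc(-c3cc(OCc4ccccc4)c(OC)c(OCc4ccccc4)c3)c(OC)c(=O)c2c1O
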